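**Plan**

- The target is read as a labdane, 19-acetoxy-7α,15-dihydroxylabda-8(17),13Z-dien-2-one. The enabling feature is that the C2 ketone is one methylene (C1) away from quaternary C10 (C20 methyl), and C9 lies between C10 and C8 with its exocyclic C17 methylene, so rings A and B share the relay C2→C1, C10→C9, C8→C17.
- Retrosynthetic cuts, in order: C12–C13 (Negishi coupling of the side-chain alkenyl iodide); then C1–C2 and C9–C10 together (acyl radical bicyclization that ends by loss of PhSO2 from C17); then C7–C8 (Nozaki–Hiyama–Kishi coupling). This leaves a C2–C7 dialdehyde ester cut out of (S)-carvone.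
- Forward: carvone is alkylated twice at its C6 (the future C4), the enone carbons are excised so that C19 and C7 appear as aldehydes, the C8–C12 alkenyl iodide is added at C7, C19 is reduced and acetylated, C7 is set, and the acid becomes the selenoester. Ring A and then ring B close in one radical chain, and the C13–C16 unit is attached last.
- Stereochemistry: C5 comes from (S)-carvone; C4 from enolate methylation anti to the isopropenyl group; C7 from a CBS reduction; C10 and C9 from the cascade (trans-decalin chair–chair transition state, with C11 cis to CH2SO2Ph in the alkene); 13Z from (Z)-3-iodobut-2-en-1-ol, coupled with retention.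

Key step: step 15

Remark on the chemistry: locants C1–C20 in the text are the labdane locants of the target; TBS = tert-butyldimethylsilyl; (S)-carvone, tert-butyl(but-3-yn-1-yloxy)dimethylsilane and but-2-yn-1-ol are taken as purchased.

**Route**

Step 1
Reactants: 1 (S)-(+)-carvone
Product: 2 tert-butyl 2-[(1R,6S)-3-methyl-2-oxo-6-(prop-1-en-2-yl)cyclohex-3-en-1-yl]acetate
Conditions: lithium diisopropylamide, THF, −78 °C; BrCH2CO2tBu, −78 → −20 °C
Reagents that add atoms: tert-butyl bromoacetate, CC(C)(C)OC(=O)CBr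
Why: Kinetic deprotonation of the cross-conjugated enone at the ring CH2 next to the carbonyl and SN2 alkylation of the lithium enolate (ketone enolate alkylation) should give mainly the trans product, whose new centre is in any case erased in step 2.

Step 2
Reactants: 2 tert-butyl 2-[(1R,6S)-3-methyl-2-oxo-6-(prop-1-en-2-yl)cyclohex-3-en-1-yl]acetate
Product: 3 tert-butyl 2-[(1S,6R)-1,3-dimethyl-2-oxo-6-(prop-1-en-2-yl)cyclohex-3-en-1-yl]acetate
Conditions: lithium diisopropylamide (1.05 equiv), THF, −78 °C; MeI, −78 → 0 °C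
Reagents that add atoms: iodomethane, CI
Why: In this enolate alkylation the ketone α-CH is several pK units more acidic than the CH2 of the hindered tert-butyl ester, and MeI should attack the tetrasubstituted enolate anti to the pseudoaxial isopropenyl group on the neighbouring carbon, which places methyl trans and the acetate arm cis to it and so fixes C4.

Step 3
Reactants: 3 tert-butyl 2-[(1S,6R)-1,3-dimethyl-2-oxo-6-(prop-1-en-2-yl)cyclohex-3-en-1-yl]acetate
Product: 4 the 3,4-epoxide of 3 (α,β-epoxy ketone)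
Conditions: 30% H2O2, NaOH (0.3 equiv), MeOH, 0 °C
Reagents that add atoms: hydrogen peroxide, OO
Why: Weitz–Scheffer nucleophilic epoxidation attacks only the electron-poor enone double bond, leaves the isopropenyl group and the tert-butyl ester alone, and creates stereocentres that are destroyed again in step 5.

Step 4
Reactants: 4 the 3,4-epoxide of 3
Product: 5 the corresponding epoxy alcohol (ring ketone reduced)
Conditions: NaBH4, MeOH, 0 °C
Reagents that add atoms: none
Why: Borohydride reduction of the ketone (epoxide and tert-butyl ester inert) brings the future C19 to the alcohol level so that the coming cleavage delivers it as an aldehyde and not as an acid, the carbinol configuration being of no consequence.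

Step 5
Reactants: 5 epoxy alcohol
Product: 8 tert-butyl (3S,4R)-3-formyl-3-methyl-6-oxo-4-(prop-1-en-2-yl)hexanoate, via triol 6 (not isolated), via hydroxy ketone 7 (not isolated)
Conditions: H5IO6 (3 equiv), THF–H2O, 0 °C → rt
Reagents that add atoms: none
Why: Periodic acid opens the trisubstituted epoxide hydrolytically and then cleaves the 1,2,3-triol twice (glycol cleavage followed by α-hydroxy ketone cleavage), excising the former ring C–CH3 unit as acetic acid, a reaction type established for terpene epoxides that carry an isopropenyl group.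

Step 6
Reactants: 9 tert-butyl(but-3-yn-1-yloxy)dimethylsilane
Product: 10 5-(TBSO)pent-2-yn-1-ol
Conditions: n-BuLi, THF, −78 °C; (CH2O)n, −78 °C → rt
Reagents that add atoms: formaldehyde (from paraformaldehyde), C=O
Why: Addition of the lithium acetylide to formaldehyde (acetylide hydroxymethylation) supplies C17 as a propargylic CH2OH.

Step 7
Reactants: 10 5-(TBSO)pent-2-yn-1-ol
Product: 12 (E)-2-iodo-5-(TBSO)pent-2-en-1-ol, via alkenylstannane 11 (not isolated)
Conditions: Bu3SnH, Mo(CO)3(CNtBu)3 (5 mol %), hydroquinone, THF, 55 °C; then I2, CH2Cl2, 0 °C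
Reagents that add atoms: iodine, II
Why: Molybdenum-catalysed syn hydrostannation of the propargylic alcohol should place tin on the alkyne carbon next to the CH2OH group, and iododestannylation with retention then gives the E iodide in which the future C11 chain is cis to the future C17 carbon.

Step 8
Reactants: 12 (E)-2-iodo-5-(TBSO)pent-2-en-1-ol
Product: 14 tert-butyl{[(E)-4-iodo-5-(phenylsulfonyl)pent-3-en-1-yl]oxy}dimethylsilane, via mesylate 13 (not isolated)
Conditions: MsCl, Et3N (1.2 equiv), CH2Cl2, −20 °C; then PhSO2Na, DMF, rt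
Reagents that add atoms: sodium benzenesulfinate, [Na+].[O-]S(=O)c1ccccc1
Why: Mesylation and SN2 displacement of the primary allylic mesylate by the sulfur atom of the sulfinate (S-alkylation of a sulfinate) install the radical leaving group on C17 without touching the alkenyl iodide or its geometry.

Step 9
Reactants: 8 tert-butyl (3S,4R)-3-formyl-3-methyl-6-oxo-4-(prop-1-en-2-yl)hexanoate; 14 tert-butyl{[(E)-4-iodo-5-(phenylsulfonyl)pent-3-en-1-yl]oxy}dimethylsilane
Product: 16 tert-butyl (3S,4R,7Z)-6-hydroxy-3-(hydroxymethyl)-3-methyl-7-[(phenylsulfonyl)methyl]-4-(prop-1-en-2-yl)-10-(TBSO)dec-7-enoate (both C6 epimers), via lactol 15 (not isolated)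
Conditions: CrCl2 (4 equiv), NiCl2 (2 mol %), DMF, rt; work-up; then NaBH4, MeOH, 0 °C
Reagents that add atoms: none
Why: In this Nozaki–Hiyama–Kishi coupling the alkenylchromium species formed through nickel catalysis should add only to the unhindered aldehyde (the α-quaternary aldehyde and the ester are spared), the new alkoxide closes onto the neopentyl aldehyde as a lactol, and borohydride then reduces that masked aldehyde to the C19 alcohol, while the unselectively formed C7 carbinol is corrected in steps 11 and 12.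

Step 10
Reactants: 16 diol (both C6 epimers)
Product: 17 tert-butyl (3S,4R,7Z)-3-(acetoxymethyl)-6-hydroxy-3-methyl-7-[(phenylsulfonyl)methyl]-4-(prop-1-en-2-yl)-10-(TBSO)dec-7-enoate (both C6 epimers)
Conditions: AcCl (1.1 equiv), 2,4,6-collidine, CH2Cl2, −78 °C
Reagents that add atoms: acetyl chloride, CC(=O)Cl
Why: Selective acylation of the primary alcohol beside the hindered secondary allylic one under acyl chloride–collidine conditions caps C19 as the acetate of the target before it can lactonise onto the ester.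

Step 11
Reactants: 17 acetate (both C6 epimers)
Product: 18 tert-butyl (3S,4R,7Z)-3-(acetoxymethyl)-3-methyl-6-oxo-7-[(phenylsulfonyl)methyl]-4-(prop-1-en-2-yl)-10-(TBSO)dec-7-enoate
Conditions: Dess–Martin periodinane, CH2Cl2, rt
Reagents that add atoms: none
Why: Dess–Martin oxidation of the secondary allylic alcohol should convert both epimers into one enone under neutral conditions that neither move the double bond nor disturb the allyl sulfone.

Step 12
Reactants: 18 enone
Product: 19 tert-butyl (3S,4R,6R,7Z)-3-(acetoxymethyl)-6-hydroxy-3-methyl-7-[(phenylsulfonyl)methyl]-4-(prop-1-en-2-yl)-10-(TBSO)dec-7-enoate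
Conditions: (S)-1-methyl-3,3-diphenyltetrahydro-1H,3H-pyrrolo[1,2-c][1,3,2]oxazaborole [(S)-Me-CBS, 0.2 equiv], catecholborane, toluene, −78 °C
Reagents that add atoms: none
Why: In this Corey–Bakshi–Shibata reduction the α-branched alkenyl group acts as the large substituent and the C6 methylene as the small one, so the (S)-catalyst should deliver hydride to the face that gives the 7R alcohol (the sense in which it reduces acetophenone to the R alcohol), while catecholborane at −78 °C leaves the alkenes alone.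

Step 13
Reactants: 19 (7R) alcohol
Product: 22 (3S,4R,6R,7Z)-3-(acetoxymethyl)-6,10-bis(TBSO)-3-methyl-7-[(phenylsulfonyl)methyl]-4-(prop-1-en-2-yl)dec-7-enoic acid, via silyl ether 20 (not isolated), via silyl ester 21 (not isolated)
Conditions: TBSOTf (4 equiv), 2,6-lutidine (6 equiv), CH2Cl2, −78 °C → rt; then pH 5 buffer, THF
Reagents that add atoms: tert-butyldimethylsilyl triflate, CC(C)(C)[Si](C)(C)OS(=O)(=O)C(F)(F)F
Why: Silylation of the secondary alcohol is followed at room temperature by silyl triflate-mediated dealkylation of the tert-butyl ester with loss of isobutene (the known silyl triflate–lutidine cleavage of tert-butyl esters and carbamates), and the labile silyl ester is hydrolysed on mildly acidic work-up that spares the acetate and the silyl ethers.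

Step 14
Reactants: 22 acid
Product: 23 Se-phenyl (3S,4R,6R,7Z)-3-(acetoxymethyl)-6,10-bis(TBSO)-3-methyl-7-[(phenylsulfonyl)methyl]-4-(prop-1-en-2-yl)dec-7-eneselenoate
Conditions: (PhSe)2, PBu3, CH2Cl2, rt
Reagents that add atoms: diphenyl diselenide, c1ccc(cc1)[Se][Se]c1ccccc1
Why: Phosphine–diselenide activation of the carboxylic acid (an acyloxyphosphonium ion captured by selenolate) is the standard preparation of Se-phenyl selenoesters and tolerates acetate, silyl ethers and the sulfone.

Step 15
Reactants: 23 selenoester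
Product: 24 (4S,5R,7R,9R,10S)-19-acetoxy-7,12-bis(TBSO)-13,14,15,16-tetranorlabd-8(17)-en-2-one
Conditions: Bu3SnH (1.3 equiv) and azobisisobutyronitrile (0.2 equiv) by syringe pump over 8 h, benzene (0.003 M), 80 °C
Reagents that add atoms: none
Why: The stannyl radical abstracts PhSe from the selenoester, the C2 acyl radical adds to the CH2 terminus C1 of the isopropenyl group (6-endo-trig, ring A, giving the cyclohexanone and the tertiary C10 radical), this radical adds to C9 of the trisubstituted C8=C9 alkene (6-endo-trig, ring B), and the tertiary C8 radical expels PhSO2•, which leaves the C8=C17 methylene and carries the chain by taking hydrogen from Bu3SnH. The closest known reactions are acyl radical polyene cyclizations of selenoesters, which close six-membered rings in the endo mode at 1,1-disubstituted and trisubstituted alkenes, and radical allylations that end by β-scission of a sulfonyl radical. C10 is set by the trans-decalin chair–chair transition state in which the C5–C6 bond is equatorial on the newly formed ring A and the C20 methyl becomes axial, anti to H5; C9 is set by the alkene geometry, because the C11 chain, cis to CH2SO2Ph and trans to C7, takes the equatorial position of that chair. The step needs endo closure twice, which the substitution pattern secures: exo attack would have to create a quaternary centre at C10 and then vicinal quaternary centres at C8 and C10, whereas endo attack gives tertiary radicals, the second of which fragments at once. It also needs the chair that carries the C7 silyloxy group axially, which should be favoured because an equatorial C7 substituent would eclipse the in-plane CH2SO2Ph group on C8 (allylic 1,2 strain) while the axial one meets only H5 and H9. Slow addition of the stannane at high dilution keeps hydrogen transfer to the acyl and C10 radicals slower than the two ring closures.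

Step 16
Reactants: 24 bis-silyl ether
Product: 25 (4S,5R,7R,9R,10S)-19-acetoxy-12-hydroxy-7-(TBSO)-13,14,15,16-tetranorlabd-8(17)-en-2-one
Conditions: HF·pyridine, pyridine, THF, 0 °C
Reagents that add atoms: none
Why: Buffered HF·pyridine cleaves the unhindered primary silyl ether much faster than the secondary, axial, allylic one (rate-based selective desilylation), and acetate, ketone and the exocyclic alkene are inert.

Step 17
Reactants: 25 primary alcohol
Product: 26 (4S,5R,7R,9R,10S)-19-acetoxy-12-iodo-7-(TBSO)-13,14,15,16-tetranorlabd-8(17)-en-2-one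
Conditions: I2, PPh3, imidazole, CH2Cl2, 0 °C → rt
Reagents that add atoms: iodine, II
Why: Appel-type iodination converts the primary alcohol into the iodide through an alkoxyphosphonium iodide (SN2) without affecting the other groups.

Step 18
Reactants: 27 but-2-yn-1-ol
Product: 29 (Z)-3-iodobut-2-en-1-ol, via alkenylalanate 28 (not isolated)
Conditions: NaAlH2(OCH2CH2OMe)2, THF, 0 °C → rt; then I2, −78 °C
Reagents that add atoms: iodine, II
Why: Hydroxyl-directed trans hydroalumination of the propargylic alcohol puts aluminium on C3 within a five-membered alkoxyalanate, and iodinolysis with retention gives the Z iodide (iodine cis to CH2OH).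

Step 19
Reactants: 29 (Z)-3-iodobut-2-en-1-ol
Product: 30 tert-butyl{[(Z)-3-iodobut-2-en-1-yl]oxy}dimethylsilane
Conditions: TBSCl, imidazole, DMF, rt
Reagents that add atoms: tert-butyldimethylsilyl chloride, CC(C)(C)[Si](C)(C)Cl
Why: Standard silylation of the primary alcohol lets the C15 and C7 oxygens be released together in the last step.

Step 20
Reactants: 26 primary iodide; 30 tert-butyl{[(Z)-3-iodobut-2-en-1-yl]oxy}dimethylsilane
Product: 32 (4S,5R,7R,9R,10S,13Z)-19-acetoxy-7,15-bis(TBSO)labda-8(17),13-dien-2-one, via alkylzinc iodide 31 (not isolated)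
Conditions: Zn dust (I2-activated), DMA, 40 °C; then 30, PdCl2(dppf) (5 mol %), THF, rt → 45 °C
Reagents that add atoms: none
Why: Zinc insertion into the primary iodide gives an alkylzinc iodide that tolerates ketone and ester, and its Negishi coupling with the alkenyl iodide proceeds with retention of alkene geometry, so C12 ends up cis to C15 as the 13Z alkene requires.

Step 21
Reactants: 32 bis-silyl ether
Product: 33 (4S,5R,7R,9R,10S,13Z)-19-acetoxy-7,15-dihydroxylabda-8(17),13-dien-2-one
Conditions: HF·pyridine, THF, rt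
Reagents that add atoms: none
Why: Fluoride-mediated desilylation removes both silyl ethers under mildly acidic conditions that should leave the primary acetate, the ketone and both alkenes untouched.

**Compound list**

1 | (S)-(+)-carvone, (5S)-2-methyl-5-(prop-1-en-2-yl)cyclohex-2-en-1-one | CC1=CC[C@H](C(C)=C)CC1=O | starting material
2 | tert-butyl 2-[(1R,6S)-3-methyl-2-oxo-6-(prop-1-en-2-yl)cyclohex-3-en-1-yl]acetate (acetate arm trans to isopropenyl) | O=C1C(C)=CC[C@H](C(C)=C)[C@H]1CC(=O)OC(C)(C)C | intermediate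
3 | tert-butyl 2-[(1S,6R)-1,3-dimethyl-2-oxo-6-(prop-1-en-2-yl)cyclohex-3-en-1-yl]acetate (methyl trans, acetate arm cis to isopropenyl) | O=C1C(C)=CC[C@H](C(C)=C)[C@]1(C)CC(=O)OC(C)(C)C | intermediate
4 | 3,4-epoxide of 3 (epoxy ketone; oxygen expected anti to isopropenyl, epoxide centres not carried on) | O=C1C2(C)OC2C[C@H](C(C)=C)[C@]1(C)CC(=O)OC(C)(C)C | intermediate
5 | epoxy alcohol from 4 (ring ketone reduced; carbinol and epoxide centres not carried on) | OC1C2(C)OC2C[C@H](C(C)=C)[C@]1(C)CC(=O)OC(C)(C)C | intermediate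
6 | tert-butyl 2-[2,3,4-trihydroxy-1,3-dimethyl-6-(prop-1-en-2-yl)cyclohexyl]acetate, quaternary and isopropenyl-bearing carbons as in 3 (triol, not isolated) | OC1C(C)(O)C(O)C[C@H](C(C)=C)[C@]1(C)CC(=O)OC(C)(C)C | intermediate
7 | tert-butyl (3S,4R)-3-(1-hydroxy-2-oxopropyl)-3-methyl-6-oxo-4-(prop-1-en-2-yl)hexanoate (hydroxy ketone, not isolated) | CC(=O)C(O)[C@@](C)(CC(=O)OC(C)(C)C)[C@@H](C(C)=C)CC=O | intermediate
8 | tert-butyl (3S,4R)-3-formyl-3-methyl-6-oxo-4-(prop-1-en-2-yl)hexanoate (C2–C7 fragment; formyl = C19, 6-oxo = C7) | CC(C)(C)OC(=O)C[C@](C)(C=O)[C@@H](C(C)=C)CC=O | intermediate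
9 | tert-butyl(but-3-yn-1-yloxy)dimethylsilane | C#CCCO[Si](C)(C)C(C)(C)C | starting material
10 | 5-(TBSO)pent-2-yn-1-ol | OCC#CCCO[Si](C)(C)C(C)(C)C | intermediate
11 | (E)-5-(TBSO)-2-(tributylstannyl)pent-2-en-1-ol (not isolated) | OC/C(=C\CCO[Si](C)(C)C(C)(C)C)[Sn](CCCC)(CCCC)CCCC | intermediate
12 | (E)-2-iodo-5-(TBSO)pent-2-en-1-ol | OC/C(I)=C\CCO[Si](C)(C)C(C)(C)C | intermediate
13 | (E)-2-iodo-5-(TBSO)pent-2-en-1-yl methanesulfonate (not isolated) | CS(=O)(=O)OC/C(I)=C\CCO[Si](C)(C)C(C)(C)C | intermediate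
14 | tert-butyl{[(E)-4-iodo-5-(phenylsulfonyl)pent-3-en-1-yl]oxy}dimethylsilane (C17, C8, C9, C11, C12 unit) | O=S(=O)(C/C(I)=C\CCO[Si](C)(C)C(C)(C)C)c1ccccc1 | intermediate
15 | six-membered lactol between the C7 hydroxyl and the C19 aldehyde: tert-butyl 2-[2-hydroxy-3-methyl-4-(prop-1-en-2-yl)-6-{(Z)-1-(phenylsulfonyl)-5-(TBSO)pent-2-en-2-yl}tetrahydro-2H-pyran-3-yl]acetate, ring C3 and C4 as in 8, both C6 epimers and both anomers (not isolated) | OC1OC(/C(CS(=O)(=O)c2ccccc2)=C/CCO[Si](C)(C)C(C)(C)C)C[C@H](C(C)=C)[C@]1(C)CC(=O)OC(C)(C)C | intermediate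
16 | tert-butyl (3S,4R,7Z)-6-hydroxy-3-(hydroxymethyl)-3-methyl-7-[(phenylsulfonyl)methyl]-4-(prop-1-en-2-yl)-10-(TBSO)dec-7-enoate, both C6 epimers (C6 = labdane C7) | CC(C)(C)OC(=O)C[C@](C)(CO)[C@@H](C(C)=C)CC(O)/C(CS(=O)(=O)c1ccccc1)=C/CCO[Si](C)(C)C(C)(C)C | intermediate
17 | tert-butyl (3S,4R,7Z)-3-(acetoxymethyl)-6-hydroxy-3-methyl-7-[(phenylsulfonyl)methyl]-4-(prop-1-en-2-yl)-10-(TBSO)dec-7-enoate, both C6 epimers | CC(C)(C)OC(=O)C[C@](C)(COC(C)=O)[C@@H](C(C)=C)CC(O)/C(CS(=O)(=O)c1ccccc1)=C/CCO[Si](C)(C)C(C)(C)C | intermediate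
18 | tert-butyl (3S,4R,7Z)-3-(acetoxymethyl)-3-methyl-6-oxo-7-[(phenylsulfonyl)methyl]-4-(prop-1-en-2-yl)-10-(TBSO)dec-7-enoate | CC(C)(C)OC(=O)C[C@](C)(COC(C)=O)[C@@H](C(C)=C)CC(=O)/C(CS(=O)(=O)c1ccccc1)=C/CCO[Si](C)(C)C(C)(C)C | intermediate
19 | tert-butyl (3S,4R,6R,7Z)-3-(acetoxymethyl)-6-hydroxy-3-methyl-7-[(phenylsulfonyl)methyl]-4-(prop-1-en-2-yl)-10-(TBSO)dec-7-enoate | CC(C)(C)OC(=O)C[C@](C)(COC(C)=O)[C@@H](C(C)=C)C[C@@H](O)/C(CS(=O)(=O)c1ccccc1)=C/CCO[Si](C)(C)C(C)(C)C | intermediate
20 | tert-butyl (3S,4R,6R,7Z)-3-(acetoxymethyl)-6,10-bis(TBSO)-3-methyl-7-[(phenylsulfonyl)methyl]-4-(prop-1-en-2-yl)dec-7-enoate (not isolated) | CC(C)(C)OC(=O)C[C@](C)(COC(C)=O)[C@@H](C(C)=C)C[C@@H](O[Si](C)(C)C(C)(C)C)/C(CS(=O)(=O)c1ccccc1)=C/CCO[Si](C)(C)C(C)(C)C | intermediate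
21 | tert-butyldimethylsilyl ester of acid 22 (not isolated) | CC(C)(C)[Si](C)(C)OC(=O)C[C@](C)(COC(C)=O)[C@@H](C(C)=C)C[C@@H](O[Si](C)(C)C(C)(C)C)/C(CS(=O)(=O)c1ccccc1)=C/CCO[Si](C)(C)C(C)(C)C | intermediate
22 | (3S,4R,6R,7Z)-3-(acetoxymethyl)-6,10-bis(TBSO)-3-methyl-7-[(phenylsulfonyl)methyl]-4-(prop-1-en-2-yl)dec-7-enoic acid | OC(=O)C[C@](C)(COC(C)=O)[C@@H](C(C)=C)C[C@@H](O[Si](C)(C)C(C)(C)C)/C(CS(=O)(=O)c1ccccc1)=C/CCO[Si](C)(C)C(C)(C)C | intermediate
23 | Se-phenyl (3S,4R,6R,7Z)-3-(acetoxymethyl)-6,10-bis(TBSO)-3-methyl-7-[(phenylsulfonyl)methyl]-4-(prop-1-en-2-yl)dec-7-eneselenoate (cyclization precursor; C11 chain cis to CH2SO2Ph) | O=C([Se]c1ccccc1)C[C@](C)(COC(C)=O)[C@@H](C(C)=C)C[C@@H](O[Si](C)(C)C(C)(C)C)/C(CS(=O)(=O)c1ccccc1)=C/CCO[Si](C)(C)C(C)(C)C | intermediate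
24 | (4S,5R,7R,9R,10S)-19-acetoxy-7,12-bis(TBSO)-13,14,15,16-tetranorlabd-8(17)-en-2-one (trans-decalin, 7α-silyloxy axial, C9 chain equatorial) | C=C1[C@H](O[Si](C)(C)C(C)(C)C)C[C@H]2[C@@](C)(COC(C)=O)CC(=O)C[C@]2(C)[C@H]1CCO[Si](C)(C)C(C)(C)C | intermediate
25 | (4S,5R,7R,9R,10S)-19-acetoxy-12-hydroxy-7-(TBSO)-13,14,15,16-tetranorlabd-8(17)-en-2-one | C=C1[C@H](O[Si](C)(C)C(C)(C)C)C[C@H]2[C@@](C)(COC(C)=O)CC(=O)C[C@]2(C)[C@H]1CCO | intermediate
26 | (4S,5R,7R,9R,10S)-19-acetoxy-12-iodo-7-(TBSO)-13,14,15,16-tetranorlabd-8(17)-en-2-one | C=C1[C@H](O[Si](C)(C)C(C)(C)C)C[C@H]2[C@@](C)(COC(C)=O)CC(=O)C[C@]2(C)[C@H]1CCI | intermediate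
27 | but-2-yn-1-ol | CC#CCO | starting material
28 | sodium 2,2-bis(2-methoxyethoxy)-3-methyl-2,5-dihydro-1,2-oxaluminol-2-uide (cyclic alkenylalanate, not isolated) | [Na+].CC1=CCO[Al-]1(OCCOC)OCCOC | intermediate
29 | (Z)-3-iodobut-2-en-1-ol | C/C(I)=C/CO | intermediate
30 | tert-butyl{[(Z)-3-iodobut-2-en-1-yl]oxy}dimethylsilane | C/C(I)=C/CO[Si](C)(C)C(C)(C)C | intermediate
31 | C12 alkylzinc iodide derived from 26 (not isolated) | C=C1[C@H](O[Si](C)(C)C(C)(C)C)C[C@H]2[C@@](C)(COC(C)=O)CC(=O)C[C@]2(C)[C@H]1CC[Zn]I | intermediate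
32 | (4S,5R,7R,9R,10S,13Z)-19-acetoxy-7,15-bis(TBSO)labda-8(17),13-dien-2-one | C=C1[C@H](O[Si](C)(C)C(C)(C)C)C[C@H]2[C@@](C)(COC(C)=O)CC(=O)C[C@]2(C)[C@H]1CC/C(C)=C\CO[Si](C)(C)C(C)(C)C | intermediate
33 | (4S,5R,7R,9R,10S,13Z)-19-acetoxy-7,15-dihydroxylabda-8(17),13-dien-2-one (CNP0277693.2) | C=C1[C@H](O)C[C@H]2[C@@](C)(COC(C)=O)CC(=O)C[C@]2(C)[C@H]1CC/C(C)=C\CO | target

**Step count**

Total: 21 steps. Longest linear sequence: 16 steps from (S)-carvone (steps 1–5, 9–17, 20, 21). The alkenyl iodide 14 takes 3 steps (6–8) and the side-chain iodide 30 takes 2 steps (18–19).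

**Steps most likely to fail**

Step 15. What may go wrong: the stannane transfers hydrogen to the acyl radical or to the C10 radical before the rings close; stannyl radicals add to the allyl sulfone; or ring B closes through a transition state that avoids the axial C7 silyloxy group and so gives the cis-fused or 9-epimeric decalin.
Fallback (the C7 oxygen is introduced after the cyclization; sets out from 8, returns at 24):
- NaBH4 in MeOH reduces both aldehydes of 8 to tert-butyl (3S,4R)-6-hydroxy-3-(hydroxymethyl)-3-methyl-4-(prop-1-en-2-yl)hexanoate F1.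
- I2/PPh3/imidazole converts only the unhindered C7 hydroxyl, giving the iodo alcohol F2, and Ac2O/pyridine gives the iodo acetate F3.
- Zinc insertion in DMA gives the alkylzinc iodide F4, and Negishi coupling with 14 under PdCl2(dppf) gives the 7-deoxy ester F5.
- TMSOTf/2,6-lutidine frees the acid F6, and (PhSe)2/PBu3 gives the selenoester F7.
- The same Bu3SnH/azobisisobutyronitrile bicyclization, now without an allylic substituent on ring B, should give the 7-deoxy decalone F8.
- Catalytic SeO2 with t-BuOOH in CH2Cl2 oxidises the C7 methylene of the 8(17)-ene from the axial α face (ene reaction and [2,3] shift, the usual course for exocyclic methylene decalins) to the 7α-alcohol F9.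
- TBSOTf/2,6-lutidine converts F9 into 24.

Step 9. What may go wrong: the alkenylnickel or alkenylchromium intermediate loses benzenesulfinate (β-elimination to an allene) faster than it adds to the aldehyde, or addition to the hindered aldehyde competes.
Fallback (no alkenylmetal; the sulfone is installed by allylic transposition; sets out from 8, returns at 18):
- Vinylmagnesium bromide (1 equiv, THF, −78 °C) adds to the unhindered aldehyde of 8 to give the vinyl lactol F10.
- NaBH4 gives the diol F11, AcCl/collidine the primary acetate F12, and Dess–Martin periodinane the vinyl ketone F13.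
- Morita–Baylis–Hillman reaction of F13 with 3-(TBSO)propanal (1,4-diazabicyclo[2.2.2]octane) gives the adduct F14, and Ac2O/DMAP its acetate F15.
- PhSO2Na in DMF displaces the acetate in the SN2′ sense to give 18 with the thermodynamically preferred geometry (C11 trans to the carbonyl).

Step 2. What may go wrong: the amide base removes a proton from the ester CH2 instead of the ring α-carbon, so that the side arm is methylated, or the methylation is not face-selective.
Fallback (carboxylate in place of the ester during methylation; sets out from 2, returns at 3):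
- TMSOTf/2,6-lutidine cleaves the tert-butyl ester of 2 to the keto acid F16.
- Lithium diisopropylamide (2.2 equiv) gives the carboxylate–enolate dianion, in which the carboxylate arm cannot be enolised, and MeI gives the methylated keto acid F17 with the same anti selectivity.
- tert-Butyl 2,2,2-trichloroacetimidate with catalytic BF3·OEt2 re-forms the ester 3.

Further compounds
F1 | step 15 | tert-butyl (3S,4R)-6-hydroxy-3-(hydroxymethyl)-3-methyl-4-(prop-1-en-2-yl)hexanoate | CC(C)(C)OC(=O)C[C@](C)(CO)[C@@H](C(C)=C)CCO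
F2 | step 15 | tert-butyl (3S,4R)-3-(hydroxymethyl)-6-iodo-3-methyl-4-(prop-1-en-2-yl)hexanoate | CC(C)(C)OC(=O)C[C@](C)(CO)[C@@H](C(C)=C)CCI
F3 | step 15 | tert-butyl (3S,4R)-3-(acetoxymethyl)-6-iodo-3-methyl-4-(prop-1-en-2-yl)hexanoate | CC(C)(C)OC(=O)C[C@](C)(COC(C)=O)[C@@H](C(C)=C)CCI
F4 | step 15 | alkylzinc iodide from F3 | CC(C)(C)OC(=O)C[C@](C)(COC(C)=O)[C@@H](C(C)=C)CC[Zn]I
F5 | step 15 | tert-butyl (3S,4R,7Z)-3-(acetoxymethyl)-3-methyl-7-[(phenylsulfonyl)methyl]-4-(prop-1-en-2-yl)-10-(TBSO)dec-7-enoate | CC(C)(C)OC(=O)C[C@](C)(COC(C)=O)[C@@H](C(C)=C)CC/C(CS(=O)(=O)c1ccccc1)=C/CCO[Si](C)(C)C(C)(C)C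
F6 | step 15 | (3S,4R,7Z)-3-(acetoxymethyl)-3-methyl-7-[(phenylsulfonyl)methyl]-4-(prop-1-en-2-yl)-10-(TBSO)dec-7-enoic acid | OC(=O)C[C@](C)(COC(C)=O)[C@@H](C(C)=C)CC/C(CS(=O)(=O)c1ccccc1)=C/CCO[Si](C)(C)C(C)(C)C
F7 | step 15 | Se-phenyl selenoester of F6 | O=C([Se]c1ccccc1)C[C@](C)(COC(C)=O)[C@@H](C(C)=C)CC/C(CS(=O)(=O)c1ccccc1)=C/CCO[Si](C)(C)C(C)(C)C
F8 | step 15 | 19-acetoxy-12-(TBSO)-13,14,15,16-tetranorlabd-8(17)-en-2-one (7-deoxy analogue of 24) | C=C1CC[C@H]2[C@@](C)(COC(C)=O)CC(=O)C[C@]2(C)[C@H]1CCO[Si](C)(C)C(C)(C)C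
F9 | step 15 | 19-acetoxy-7α-hydroxy-12-(TBSO)-13,14,15,16-tetranorlabd-8(17)-en-2-one | C=C1[C@H](O)C[C@H]2[C@@](C)(COC(C)=O)CC(=O)C[C@]2(C)[C@H]1CCO[Si](C)(C)C(C)(C)C
F10 | step 9 | tert-butyl 2-[2-hydroxy-3-methyl-4-(prop-1-en-2-yl)-6-vinyltetrahydro-2H-pyran-3-yl]acetate (lactol, C6 epimers and anomers) | OC1OC(C=C)C[C@H](C(C)=C)[C@]1(C)CC(=O)OC(C)(C)C
F11 | step 9 | tert-butyl (3S,4R)-6-hydroxy-3-(hydroxymethyl)-3-methyl-4-(prop-1-en-2-yl)oct-7-enoate (C6 epimers) | CC(C)(C)OC(=O)C[C@](C)(CO)[C@@H](C(C)=C)CC(O)C=C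
F12 | step 9 | tert-butyl (3S,4R)-3-(acetoxymethyl)-6-hydroxy-3-methyl-4-(prop-1-en-2-yl)oct-7-enoate (C6 epimers) | CC(C)(C)OC(=O)C[C@](C)(COC(C)=O)[C@@H](C(C)=C)CC(O)C=C
F13 | step 9 | tert-butyl (3S,4R)-3-(acetoxymethyl)-3-methyl-6-oxo-4-(prop-1-en-2-yl)oct-7-enoate | CC(C)(C)OC(=O)C[C@](C)(COC(C)=O)[C@@H](C(C)=C)CC(=O)C=C
F14 | step 9 | tert-butyl (3S,4R)-3-(acetoxymethyl)-8-hydroxy-3-methyl-7-methylidene-6-oxo-4-(prop-1-en-2-yl)-10-(TBSO)decanoate (C8 epimers) | CC(C)(C)OC(=O)C[C@](C)(COC(C)=O)[C@@H](C(C)=C)CC(=O)C(=C)C(O)CCO[Si](C)(C)C(C)(C)C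
F15 | step 9 | tert-butyl (3S,4R)-8-acetoxy-3-(acetoxymethyl)-3-methyl-7-methylidene-6-oxo-4-(prop-1-en-2-yl)-10-(TBSO)decanoate (C8 epimers) | CC(C)(C)OC(=O)C[C@](C)(COC(C)=O)[C@@H](C(C)=C)CC(=O)C(=C)C(OC(C)=O)CCO[Si](C)(C)C(C)(C)C
F16 | step 2 | 2-[(1R,6S)-3-methyl-2-oxo-6-(prop-1-en-2-yl)cyclohex-3-en-1-yl]acetic acid | O=C1C(C)=CC[C@H](C(C)=C)[C@H]1CC(=O)O
F17 | step 2 | 2-[(1S,6R)-1,3-dimethyl-2-oxo-6-(prop-1-en-2-yl)cyclohex-3-en-1-yl]acetic acid | O=C1C(C)=CC[C@H](C(C)=C)[C@]1(C)CC(=O)O
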